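**Plan**
- Retrosynthetic cuts: the ring C aryl ether O1–C8a; the C3–C4 bond (aldol between a ring B acetic acid unit and a ring A aldehyde); the ring D ether O–C2''; then ring B at C1'–C2', C3'–C4' and C4'–C5' (C1'–C6' arising from a 1,2-shift), which leaves a diazo enone and a siloxyalkyne.
- Forward order: ring B is built first from two acyclic pieces, ring D is closed onto it, the ring A aldehyde is attached by aldol, and ring C is closed last by O-arylation.
- Enabling feature: ring B is a 1,2,3,4-tetrasubstituted resorcinol (C1' bears C3 of ring C, C2' an oxygen, C3' the CH2 of ring D, C4' the ring D oxygen). Its two meta oxygens map onto a ketene oxygen and an ynol ether oxygen, so the ring is born with C4'–OH free and C2'–O silylated.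
- Stereochemistry: C3'' (R) comes from (R,R)-salen manganese epoxidation of a chromene followed by benzylic C–O hydrogenolysis; C3 (R) and C4 (S) are set together by an Evans syn-aldol with the (S)-4-benzyl oxazolidinone, the syn adduct becoming the 3,4-trans chromanol.

Key step: step 5

Remark: unprimed locants refer to the chroman-4-ol (rings A and C), primed to ring B, double-primed to ring D; it is assumed that the silyloxy group next to the chromene double bond does not alter the usual facial preference of the (R,R)-salen manganese catalyst for 2,2-dimethylchromenes.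

**Step 1**
Reactants: 1 methyl 4-chloro-4-oxobutanoate
Product: 2 methyl 4-oxohex-5-enoate
Conditions: CH2=CHSnBu3, PdCl2(PPh3)2 (2 mol%), BHT (trace), toluene, 60 °C
Reagents that add atoms: tributyl(vinyl)stannane, C=C[Sn](CCCC)(CCCC)CCCC
Why: Stille acylation of an acid chloride: oxidative addition of the acyl chloride to zerovalent palladium formed in situ, vinyl transfer from tin and reductive elimination should give the vinyl ketone without touching the methyl ester.

**Step 2**
Reactants: 2 methyl 4-oxohex-5-enoate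
Product: 4 methyl 3-diazo-4-oxohex-5-enoate, via trifluoroacetyl ketone 3 (not isolated)
Conditions: LiN(SiMe3)2, THF, −78 °C; CF3CO2CH2CF3, −78 °C; 1 M HCl work-up; then MsN3, Et3N, H2O (1 equiv), MeCN, 25 °C
Reagents that add atoms: methanesulfonyl azide, CS(=O)(=O)N=[N+]=[N-]
Why: Detrifluoroacetylative diazo transfer (Danheiser procedure for enones): C3 is the only enolisable position of the ketone and is more acidic than the ester α-CH2, so the kinetic lithium enolate is trifluoroacetylated there and the activated 1,3-dicarbonyl accepts the diazo group with loss of the trifluoroacetyl group.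

**Step 3**
Reactants: 5 4-methylpent-3-enoic acid
Product: 6 methyl 4-methylpent-3-enoate
Conditions: MeI, K2CO3, DMF, 25 °C
Reagents that add atoms: iodomethane, CI
Why: SN2 O-alkylation of the carboxylate under mild base should leave the β,γ-double bond in place and avoids the acid that would lactonise this acid.

**Step 4**
Reactants: 6 methyl 4-methylpent-3-enoate
Product: 9 triisopropyl[(5-methylhex-4-en-1-yn-1-yl)oxy]silane, via dibromo enolate 7 (not isolated), via lithium ynolate 8 (not isolated)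
Conditions: CH2Br2, LiTMP (from TMP, n-BuLi), THF, −78 °C; add 6; n-BuLi, −78 → 25 °C; then TIPSOTf, −78 → 0 °C
Reagents that add atoms: dibromomethane, BrCBr; triisopropylsilyl trifluoromethanesulfonate, CC(C)[Si](OS(=O)(=O)C(F)(F)F)(C(C)C)C(C)C
Why: Kowalski ester homologation: LiCHBr2 adds to the ester, bromine–lithium exchange on the dibromo ketone enolate triggers a carbenoid 1,2-shift to the ynolate, and the bulky silyl triflate should trap it on oxygen.

**Step 5**
Reactants: 4 methyl 3-diazo-4-oxohex-5-enoate; 9 triisopropyl[(5-methylhex-4-en-1-yn-1-yl)oxy]silane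
Product: 14 methyl 2-[4-hydroxy-3-(3-methylbut-2-en-1-yl)-2-(triisopropylsilyloxy)phenyl]acetate, via vinylketene 10 (not isolated), via 4-vinylcyclobutenone 11 (not isolated), via dienylketene 12 (not isolated), via cyclohexa-2,4-dienone 13 (not isolated)
Conditions: hν (254 nm, low-pressure Hg lamp, Vycor), ClCH2CH2Cl (degassed), 25 °C; then 80 °C
Reagents that add atoms: none
Why: Light expels N2 from 4 and the vinyl group shifts to the carbene carbon (photochemical Wolff rearrangement, C1'–C6'), giving vinylketene 10, whose ketene C=C adds to the electron-rich siloxyalkyne in a [2+2] cycloaddition (C1'–C2', C3'–C4') to form vinylcyclobutenone 11. On warming, 11 opens by 4π-electrocyclic cleavage to dienylketene 12, which closes ring B by thermal disrotatory 6π-electrocyclisation (C4'–C5') and tautomerises from dienone 13 to the phenol; this is the Danheiser benzannulation in its diazo ketone/siloxyalkyne form. No stereocentre is formed. The step needs regiocontrol in the [2+2], which the polarised ynol ether supplies: its nucleophilic carbon β to oxygen (the prenyl-bearing one) bonds to the ketene carbonyl carbon, so the prenyl group ends up between the two oxygens. It also needs the ketene to choose the alkyne over the prenyl alkene, which the far higher reactivity of ynol ethers toward ketenes should ensure; the ketene oxygen emerges as the free C4' hydroxyl and the ynol oxygen stays silylated at C2'.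

**Step 6**
Reactants: 14 methyl 2-[4-hydroxy-3-(3-methylbut-2-en-1-yl)-2-(triisopropylsilyloxy)phenyl]acetate
Product: 16 methyl 2-[2,2-dimethyl-5-(triisopropylsilyloxy)-2H-chromen-6-yl]acetate, via o-quinone methide 15 (not isolated)
Conditions: DDQ (1.1 equiv), toluene, 80 °C
Reagents that add atoms: none
Why: DDQ dehydrogenation of an o-prenylphenol: hydride abstraction from the benzylic and allylic CH2 gives o-quinone methide 15, which closes ring D by oxa-6π-electrocyclisation, and only the free C4' phenol can take part because O2' is silylated.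

**Step 7**
Reactants: 16 methyl 2-[2,2-dimethyl-5-(triisopropylsilyloxy)-2H-chromen-6-yl]acetate
Product: 17 methyl 2-[(3R,4R)-3,4-epoxy-2,2-dimethyl-5-(triisopropylsilyloxy)-3,4-dihydro-2H-chromen-6-yl]acetate
Conditions: (R,R)-[N,N'-bis(3,5-di-tert-butylsalicylidene)cyclohexane-1,2-diaminato]manganese chloride (4 mol%), 4-phenylpyridine N-oxide, NaOCl (aq., pH 11.3), CH2Cl2, 0 °C
Reagents that add atoms: sodium hypochlorite, [Na+].[O-]Cl
Why: Jacobsen–Katsuki epoxidation, for which aryl-conjugated cis-alkenes of the 2,2-dimethylchromene type are the classic substrates; the (R,R) ligand directs oxygen to the face that gives the (3R,4R)-epoxide and thereby fixes the future ring D carbinol as R.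

**Step 8**
Reactants: 17 methyl 2-[(3R,4R)-3,4-epoxy-2,2-dimethyl-5-(triisopropylsilyloxy)-3,4-dihydro-2H-chromen-6-yl]acetate
Product: 18 methyl 2-[(3R)-3-hydroxy-2,2-dimethyl-5-(triisopropylsilyloxy)chroman-6-yl]acetate
Conditions: H2 (1 atm), Pd/C (10%), EtOAc, Et3N (trace), 25 °C
Reagents that add atoms: none
Why: Catalytic hydrogenolysis of an aryl epoxide cleaves only the benzylic C4–O bond, so the C3–O bond and its R configuration are retained, while the ester and the aryl silyl ether are inert.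

**Step 9**
Reactants: 18 methyl 2-[(3R)-3-hydroxy-2,2-dimethyl-5-(triisopropylsilyloxy)chroman-6-yl]acetate
Product: 19 methyl 2-[(3R)-3-(tert-butyldimethylsilyloxy)-2,2-dimethyl-5-(triisopropylsilyloxy)chroman-6-yl]acetate
Conditions: TBSOTf, 2,6-lutidine, CH2Cl2, 0 °C
Reagents that add atoms: tert-butyldimethylsilyl trifluoromethanesulfonate, CC(C)(C)[Si](C)(C)OS(=O)(=O)C(F)(F)F
Why: Silyl triflate silylation is the standard way to protect a hindered secondary alcohol, here masking it for the acylation and boron aldol that follow.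

**Step 10**
Reactants: 19 methyl 2-[(3R)-3-(tert-butyldimethylsilyloxy)-2,2-dimethyl-5-(triisopropylsilyloxy)chroman-6-yl]acetate
Product: 20 2-[(3R)-3-(tert-butyldimethylsilyloxy)-2,2-dimethyl-5-(triisopropylsilyloxy)chroman-6-yl]acetic acid
Conditions: LiOH·H2O, THF/H2O, 0 → 25 °C; then 1 M HCl to pH 4, 0 °C
Reagents that add atoms: lithium hydroxide, [Li+].[OH-]
Why: Saponification of an unhindered methyl arylacetate is fast, whereas the doubly ortho-flanked aryl triisopropylsilyl ether and the secondary alkyl silyl ether should resist cold LiOH.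

**Step 11**
Reactants: 20 2-[(3R)-3-(tert-butyldimethylsilyloxy)-2,2-dimethyl-5-(triisopropylsilyloxy)chroman-6-yl]acetic acid; 21 (S)-4-benzyl-2-oxazolidinone
Product: 23 (S)-4-benzyl-3-{2-[(3R)-3-(tert-butyldimethylsilyloxy)-2,2-dimethyl-5-(triisopropylsilyloxy)chroman-6-yl]acetyl}oxazolidin-2-one, via mixed pivalic anhydride 22 (not isolated)
Conditions: PivCl, Et3N, THF, −20 °C; then 21, LiCl, −20 → 25 °C
Reagents that add atoms: none
Why: Mixed-anhydride N-acylation of the oxazolidinone with LiCl assistance: the tert-butyl group blocks the pivaloyl carbonyl, so the auxiliary should attack the arylacetyl carbonyl.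

**Step 12**
Reactants: 24 2-bromo-4-hydroxybenzaldehyde
Product: 25 2-bromo-4-(triisopropylsilyloxy)benzaldehyde
Conditions: TIPSCl, imidazole, CH2Cl2, 25 °C
Reagents that add atoms: chlorotriisopropylsilane, CC(C)[Si](Cl)(C(C)C)C(C)C
Why: Imidazole-mediated phenol silylation; the triisopropylsilyl group is chosen so that this aryl ether survives the later carbonate base at elevated temperature.

**Step 13**
Reactants: 23 (S)-4-benzyl-3-{2-[(3R)-3-(tert-butyldimethylsilyloxy)-2,2-dimethyl-5-(triisopropylsilyloxy)chroman-6-yl]acetyl}oxazolidin-2-one; 25 2-bromo-4-(triisopropylsilyloxy)benzaldehyde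
Product: 28 (S)-4-benzyl-3-{(2S,3S)-3-[2-bromo-4-(triisopropylsilyloxy)phenyl]-2-[(3R)-3-(tert-butyldimethylsilyloxy)-2,2-dimethyl-5-(triisopropylsilyloxy)chroman-6-yl]-3-hydroxypropanoyl}oxazolidin-2-one, via boron Z-enolate 26 (not isolated), via boron aldolate 27 (not isolated)
Conditions: Bu2BOTf, i-Pr2NEt, CH2Cl2, −78 → 0 °C; 25, −78 → 0 °C; then pH 7 buffer, MeOH, H2O2, 0 °C
Reagents that add atoms: none
Why: Evans syn-aldol: the Z-boron enolate reacts through a Zimmerman–Traxler chair in which the benzyl group of the auxiliary shields one enolate face, which should give the (2S,3S) syn adduct and so set both C3 (R) and C4 (S) of the later chromanol.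

**Step 14**
Reactants: 28 (S)-4-benzyl-3-{(2S,3S)-3-[2-bromo-4-(triisopropylsilyloxy)phenyl]-2-[(3R)-3-(tert-butyldimethylsilyloxy)-2,2-dimethyl-5-(triisopropylsilyloxy)chroman-6-yl]-3-hydroxypropanoyl}oxazolidin-2-one
Product: 29 (1S,2R)-1-[2-bromo-4-(triisopropylsilyloxy)phenyl]-2-[(3R)-3-(tert-butyldimethylsilyloxy)-2,2-dimethyl-5-(triisopropylsilyloxy)chroman-6-yl]propane-1,3-diol
Conditions: LiBH4, THF, MeOH (1.5 equiv), 0 °C
Reagents that add atoms: none
Why: Reductive cleavage of the N-acyl oxazolidinone with LiBH4 attacks the exocyclic imide carbonyl and gives the primary alcohol without touching the stereocentres, the aryl bromide or the silyl ethers (the descriptor at C2 changes only because of priorities).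

**Step 15**
Reactants: 29 (1S,2R)-1-[2-bromo-4-(triisopropylsilyloxy)phenyl]-2-[(3R)-3-(tert-butyldimethylsilyloxy)-2,2-dimethyl-5-(triisopropylsilyloxy)chroman-6-yl]propane-1,3-diol
Product: 30 (3R,4S)-3-[(3R)-3-(tert-butyldimethylsilyloxy)-2,2-dimethyl-5-(triisopropylsilyloxy)chroman-6-yl]-7-(triisopropylsilyloxy)chroman-4-ol
Conditions: CuI (10 mol%), 3,4,7,8-tetramethyl-1,10-phenanthroline (20 mol%), Cs2CO3, toluene, 100 °C
Reagents that add atoms: none
Why: Intramolecular Ullmann-type copper-catalysed O-arylation: only the primary alkoxide can reach the C–Br carbon through a six-membered ring (the benzylic hydroxyl would have to form a four-membered ring), so ring C should close with both stereocentres untouched.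

**Step 16**
Reactants: 30 (3R,4S)-3-[(3R)-3-(tert-butyldimethylsilyloxy)-2,2-dimethyl-5-(triisopropylsilyloxy)chroman-6-yl]-7-(triisopropylsilyloxy)chroman-4-ol
Product: 31 (3R,4S)-3-[(3R)-3,5-dihydroxy-2,2-dimethylchroman-6-yl]chroman-4,7-diol
Conditions: TBAF, AcOH (1:1), THF, 0 → 25 °C; pH 7 phosphate work-up
Reagents that add atoms: none
Why: Fluoride-mediated global desilylation under buffered, non-acidic conditions should free the three hydroxyls while sparing the C4 benzylic alcohol, which acid would ionise through the para C7 phenol and close onto the C2' hydroxyl.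

**Compound list**
1 | methyl 4-chloro-4-oxobutanoate | COC(=O)CCC(Cl)=O | starting material
2 | methyl 4-oxohex-5-enoate | C=CC(=O)CCC(=O)OC | intermediate
3 | methyl 4-oxo-3-(2,2,2-trifluoroacetyl)hex-5-enoate (racemic, largely enolised) | C=CC(=O)C(CC(=O)OC)C(=O)C(F)(F)F | intermediate
4 | methyl 3-diazo-4-oxohex-5-enoate | C=CC(=O)C(=[N+]=[N-])CC(=O)OC | intermediate
5 | 4-methylpent-3-enoic acid | CC(C)=CCC(O)=O | starting material
6 | methyl 4-methylpent-3-enoate | COC(=O)CC=C(C)C | intermediate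
7 | lithium 1,1-dibromo-5-methylhexa-1,4-dien-2-olate | [Li+].[O-]C(CC=C(C)C)=C(Br)Br | intermediate
8 | lithium 5-methylhex-4-en-1-yn-1-olate | [Li+].[O-]C#CCC=C(C)C | intermediate
9 | triisopropyl[(5-methylhex-4-en-1-yn-1-yl)oxy]silane | CC(C)=CCC#CO[Si](C(C)C)(C(C)C)C(C)C | intermediate
10 | methyl 3-(oxomethylidene)pent-4-enoate (vinylketene) | C=CC(CC(=O)OC)=C=O | intermediate
11 | methyl 2-[1-ethenyl-3-(3-methylbut-2-en-1-yl)-4-oxo-2-(triisopropylsilyloxy)cyclobut-2-en-1-yl]acetate (racemic) | COC(=O)CC1(C=C)C(=O)C(CC=C(C)C)=C1O[Si](C(C)C)(C(C)C)C(C)C | intermediate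
12 | methyl (3E)-3-ethenyl-5-(3-methylbut-2-en-1-yl)-6-oxo-4-(triisopropylsilyloxy)hexa-3,5-dienoate (dienylketene) | O=C=C(CC=C(C)C)/C(O[Si](C(C)C)(C(C)C)C(C)C)=C(CC(=O)OC)\C=C | intermediate
13 | methyl 2-[5-(3-methylbut-2-en-1-yl)-4-oxo-6-(triisopropylsilyloxy)cyclohexa-1,5-dien-1-yl]acetate | O=C1CC=C(CC(=O)OC)C(O[Si](C(C)C)(C(C)C)C(C)C)=C1CC=C(C)C | intermediate
14 | methyl 2-[4-hydroxy-3-(3-methylbut-2-en-1-yl)-2-(triisopropylsilyloxy)phenyl]acetate | COC(=O)Cc1ccc(O)c(CC=C(C)C)c1O[Si](C(C)C)(C(C)C)C(C)C | intermediate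
15 | methyl 2-[5-(3-methylbut-2-en-1-ylidene)-4-oxo-6-(triisopropylsilyloxy)cyclohexa-1,3-dien-1-yl]acetate (o-quinone methide, butenylidene chain syn to C=O) | O=C1C=CC(CC(=O)OC)=C(O[Si](C(C)C)(C(C)C)C(C)C)/C1=C/C=C(C)C | intermediate
16 | methyl 2-[2,2-dimethyl-5-(triisopropylsilyloxy)-2H-chromen-6-yl]acetate | COC(=O)Cc1ccc2OC(C)(C)C=Cc2c1O[Si](C(C)C)(C(C)C)C(C)C | intermediate
17 | methyl 2-[(3R,4R)-3,4-epoxy-2,2-dimethyl-5-(triisopropylsilyloxy)-3,4-dihydro-2H-chromen-6-yl]acetate | COC(=O)Cc1ccc2OC(C)(C)[C@@H]3O[C@@H]3c2c1O[Si](C(C)C)(C(C)C)C(C)C | intermediate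
18 | methyl 2-[(3R)-3-hydroxy-2,2-dimethyl-5-(triisopropylsilyloxy)chroman-6-yl]acetate | COC(=O)Cc1ccc2OC(C)(C)[C@H](O)Cc2c1O[Si](C(C)C)(C(C)C)C(C)C | intermediate
19 | methyl 2-[(3R)-3-(tert-butyldimethylsilyloxy)-2,2-dimethyl-5-(triisopropylsilyloxy)chroman-6-yl]acetate | COC(=O)Cc1ccc2OC(C)(C)[C@H](O[Si](C)(C)C(C)(C)C)Cc2c1O[Si](C(C)C)(C(C)C)C(C)C | intermediate
20 | 2-[(3R)-3-(tert-butyldimethylsilyloxy)-2,2-dimethyl-5-(triisopropylsilyloxy)chroman-6-yl]acetic acid | OC(=O)Cc1ccc2OC(C)(C)[C@H](O[Si](C)(C)C(C)(C)C)Cc2c1O[Si](C(C)C)(C(C)C)C(C)C | intermediate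
21 | (S)-4-benzyl-2-oxazolidinone | O=C1N[C@@H](Cc2ccccc2)CO1 | starting material
22 | 2-[(3R)-3-(tert-butyldimethylsilyloxy)-2,2-dimethyl-5-(triisopropylsilyloxy)chroman-6-yl]acetic pivalic anhydride | CC(C)(C)C(=O)OC(=O)Cc1ccc2OC(C)(C)[C@H](O[Si](C)(C)C(C)(C)C)Cc2c1O[Si](C(C)C)(C(C)C)C(C)C | intermediate
23 | (S)-4-benzyl-3-{2-[(3R)-3-(tert-butyldimethylsilyloxy)-2,2-dimethyl-5-(triisopropylsilyloxy)chroman-6-yl]acetyl}oxazolidin-2-one | O=C(Cc1ccc2OC(C)(C)[C@H](O[Si](C)(C)C(C)(C)C)Cc2c1O[Si](C(C)C)(C(C)C)C(C)C)N1[C@@H](Cc2ccccc2)COC1=O | intermediate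
24 | 2-bromo-4-hydroxybenzaldehyde | O=Cc1ccc(O)cc1Br | starting material
25 | 2-bromo-4-(triisopropylsilyloxy)benzaldehyde | O=Cc1ccc(O[Si](C(C)C)(C(C)C)C(C)C)cc1Br | intermediate
26 | dibutylboron (Z)-enolate of 23 | CCCCB(CCCC)O/C(N1[C@@H](Cc2ccccc2)COC1=O)=C\c1ccc2OC(C)(C)[C@H](O[Si](C)(C)C(C)(C)C)Cc2c1O[Si](C(C)C)(C(C)C)C(C)C | intermediate
27 | O-dibutylboryl aldolate of 28 | CC1(C)Oc2ccc([C@H](C(=O)N3[C@@H](Cc4ccccc4)COC3=O)[C@H](OB(CCCC)CCCC)c3ccc(O[Si](C(C)C)(C(C)C)C(C)C)cc3Br)c(O[Si](C(C)C)(C(C)C)C(C)C)c2C[C@H]1O[Si](C)(C)C(C)(C)C | intermediate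
28 | (S)-4-benzyl-3-{(2S,3S)-3-[2-bromo-4-(triisopropylsilyloxy)phenyl]-2-[(3R)-3-(tert-butyldimethylsilyloxy)-2,2-dimethyl-5-(triisopropylsilyloxy)chroman-6-yl]-3-hydroxypropanoyl}oxazolidin-2-one | CC1(C)Oc2ccc([C@H](C(=O)N3[C@@H](Cc4ccccc4)COC3=O)[C@H](O)c3ccc(O[Si](C(C)C)(C(C)C)C(C)C)cc3Br)c(O[Si](C(C)C)(C(C)C)C(C)C)c2C[C@H]1O[Si](C)(C)C(C)(C)C | intermediate
29 | (1S,2R)-1-[2-bromo-4-(triisopropylsilyloxy)phenyl]-2-[(3R)-3-(tert-butyldimethylsilyloxy)-2,2-dimethyl-5-(triisopropylsilyloxy)chroman-6-yl]propane-1,3-diol | CC1(C)Oc2ccc([C@H](CO)[C@H](O)c3ccc(O[Si](C(C)C)(C(C)C)C(C)C)cc3Br)c(O[Si](C(C)C)(C(C)C)C(C)C)c2C[C@H]1O[Si](C)(C)C(C)(C)C | intermediate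
30 | (3R,4S)-3-[(3R)-3-(tert-butyldimethylsilyloxy)-2,2-dimethyl-5-(triisopropylsilyloxy)chroman-6-yl]-7-(triisopropylsilyloxy)chroman-4-ol | CC1(C)Oc2ccc([C@@H]3COc4cc(O[Si](C(C)C)(C(C)C)C(C)C)ccc4[C@H]3O)c(O[Si](C(C)C)(C(C)C)C(C)C)c2C[C@H]1O[Si](C)(C)C(C)(C)C | intermediate
31 | (3R,4S)-3-[(3R)-3,5-dihydroxy-2,2-dimethylchroman-6-yl]chroman-4,7-diol | CC1(C)Oc2ccc([C@@H]3COc4cc(O)ccc4[C@H]3O)c(O)c2C[C@H]1O | target

**Step count and risks**

Total step count: 16. Longest linear sequence: 13 steps (steps 1, 2, 5–11, 13–16 from 1; equally 3, 4, 5–11, 13–16 from 5).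

The three steps most likely to fail:

Step 5. The transient vinylketene may be lost before the siloxyalkyne captures it, and diazo ketone 4 may itself be consumed by polymerisation through its vinyl ketone or by a carbene 1,2-hydrogen shift on irradiation. The fallback generates the same vinylketene thermally, without a diazo compound; it sets out from siloxyalkyne 9 and comes back to the route at phenol 14. But-3-enoic acid would be converted into its dianion (LiN(i-Pr)2, 2.2 equiv, THF, −78 °C) and alkylated at the α-carbon with methyl bromoacetate to give 2-ethenylbutanedioic acid 4-methyl ester F1. Oxalyl chloride with a trace of DMF would turn it into methyl 3-(chlorocarbonyl)pent-4-enoate F2. Slow addition of F2 to Et3N and 9 in toluene at 25 °C, then heating to 80–110 °C, should form vinylketene 10 by dehydrochlorination and carry it through 11, 12 and 13 to 14. This fallback also makes steps 1 and 2 unnecessary.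

Step 15. Oxidative addition at the electron-rich aryl bromide may be slow, and at the temperature then required silyl migration from the aryl oxygens to the alkoxides, or reductive loss of bromine, may outrun ring closure. The fallback forms the alkyl–oxygen bond of ring C instead of the aryl–oxygen bond; it sets out from imide 23 and comes back at chromanol 30. Commercial 2,4-dihydroxybenzaldehyde would be silylated at the non-chelated 4-hydroxyl (TIPSCl, imidazole) to give 2-hydroxy-4-(triisopropylsilyloxy)benzaldehyde F3 and allylated (allyl bromide, K2CO3, acetone) to give 2-(allyloxy)-4-(triisopropylsilyloxy)benzaldehyde F4. The Evans aldol of 23 with F4 under the conditions of step 13 should give the (2S,3S) syn-aldol imide F5, and LiBH4 the (1S,2R)-diol F6. Pd(PPh3)4 with morpholine would remove the allyl group to give the phenol diol F7. A Mitsunobu reaction (PPh3, DIAD, THF, 0 °C) should then close ring C by SN2 attack of the phenol on the activated primary carbinol, leaving the stereocentres untouched, to give 30.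

Step 4. LiTMP or LiCHBr2 may deprotonate the doubly activated α-position of the β,γ-unsaturated ester, with migration of the double bond into conjugation, instead of adding to the carbonyl. The fallback reaches the ynolate by oxidation of an acetylide; it sets out from ester 6 and comes back at siloxyalkyne 9 through ynolate 8. Reduction with i-Bu2AlH (CH2Cl2, −78 °C) would give 4-methylpent-3-enal F8, and Corey–Fuchs olefination (CBr4, PPh3) 1,1-dibromo-5-methylhexa-1,4-diene F9. Treatment with n-BuLi (2 equiv, THF, −78 °C) should give lithium 5-methylhex-4-en-1-yn-1-ide F10. Oxidation with LiOOt-Bu (from t-BuOOH and LiN(SiMe3)2) should give ynolate 8, which TIPSOTf silylates to 9.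

**Further compounds**
F1 | step 5 | 2-ethenylbutanedioic acid 4-methyl ester (racemic) | C=CC(CC(=O)OC)C(O)=O
F2 | step 5 | methyl 3-(chlorocarbonyl)pent-4-enoate (racemic) | C=CC(CC(=O)OC)C(Cl)=O
F3 | step 15 | 2-hydroxy-4-(triisopropylsilyloxy)benzaldehyde | O=Cc1ccc(O[Si](C(C)C)(C(C)C)C(C)C)cc1O
F4 | step 15 | 2-(allyloxy)-4-(triisopropylsilyloxy)benzaldehyde | C=CCOc1cc(O[Si](C(C)C)(C(C)C)C(C)C)ccc1C=O
F5 | step 15 | (S)-4-benzyl-3-{(2S,3S)-3-[2-(allyloxy)-4-(triisopropylsilyloxy)phenyl]-2-[(3R)-3-(tert-butyldimethylsilyloxy)-2,2-dimethyl-5-(triisopropylsilyloxy)chroman-6-yl]-3-hydroxypropanoyl}oxazolidin-2-one | CC1(C)Oc2ccc([C@H](C(=O)N3[C@@H](Cc4ccccc4)COC3=O)[C@H](O)c3ccc(O[Si](C(C)C)(C(C)C)C(C)C)cc3OCC=C)c(O[Si](C(C)C)(C(C)C)C(C)C)c2C[C@H]1O[Si](C)(C)C(C)(C)C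
F6 | step 15 | (1S,2R)-1-[2-(allyloxy)-4-(triisopropylsilyloxy)phenyl]-2-[(3R)-3-(tert-butyldimethylsilyloxy)-2,2-dimethyl-5-(triisopropylsilyloxy)chroman-6-yl]propane-1,3-diol | CC1(C)Oc2ccc([C@H](CO)[C@H](O)c3ccc(O[Si](C(C)C)(C(C)C)C(C)C)cc3OCC=C)c(O[Si](C(C)C)(C(C)C)C(C)C)c2C[C@H]1O[Si](C)(C)C(C)(C)C
F7 | step 15 | (1S,2R)-2-[(3R)-3-(tert-butyldimethylsilyloxy)-2,2-dimethyl-5-(triisopropylsilyloxy)chroman-6-yl]-1-[2-hydroxy-4-(triisopropylsilyloxy)phenyl]propane-1,3-diol | CC1(C)Oc2ccc([C@H](CO)[C@H](O)c3ccc(O[Si](C(C)C)(C(C)C)C(C)C)cc3O)c(O[Si](C(C)C)(C(C)C)C(C)C)c2C[C@H]1O[Si](C)(C)C(C)(C)C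
F8 | step 4 | 4-methylpent-3-enal | CC(C)=CCC=O
F9 | step 4 | 1,1-dibromo-5-methylhexa-1,4-diene | CC(C)=CCC=C(Br)Br
F10 | step 4 | lithium 5-methylhex-4-en-1-yn-1-ide | [Li]C#CCC=C(C)C
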